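The numbers of this flask are invented, and the outcome is calculated.

Before filling a plate with solid substrate, decide one thing first: will the charge dissolve completely, or will solid stay on the bottom?

    starting material ⇌ target (K1 = 1.2, k1 = 3.73 × 10⁻⁴ s⁻¹)
    target ⇌ isomer of the product A (K2 = 2.64, k2 = 0.00112 s⁻¹)
    isomer of the product A ⇌ isomer of the product B (K3 = 0.809, k3 = 6.09 × 10⁻⁴ s⁻¹)
    isomer of the product B ⇌ starting material (k4 = 4.19 × 10⁻⁴ s⁻¹)
    solid substrate ⇌ starting material, rate k5*(cs5 - [starting material]) while solid is left; crystals form when [starting material] > cs5 (cs5 = 0.074 M, k5 = 4.68 × 10⁻⁴ s⁻¹)
    starting material ⇌ dormant form (K6 = 1.8, k6 = 1.17 × 10⁻⁴ s⁻¹)

solid substrate 0.40 M; time 6.0 d

- the state of affairs at 6.0 d: stopped, and by what, or still going (for what has run out or reacted, a solid counts together with what of it has only dissolved) (forward and back rates have come level / all of the solid substrate has reacted / it is still moving)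
- part of the solid substrate that has turned into other species by 6.0 d (what has only dissolved does not count)
- how much target there is at 6.0 d, in percent of the solid substrate charged
- how much isomer of the product A there is at 6.0 d, in percent of the solid substrate charged

- solid, in amounts per volume of the solution: solid substrate
- at the start none of the solid substrate is in solution
- what has only dissolved of solid substrate counts as not reacted
- what has gone from starting material into another species counts as reacted, even if it can come back
- the reaction counts as stopped when no species that holds the solid substrate changes by six tenths of a point or more over the second half of the time
- run time (flask): 6.0 d

Two chemists argue over this flask. The first says that a flask with solid in it stays saturated: starting material sits at its solubility of 0.074 M, and the equilibrium constants then put target at 0.0888 M and isomer of the product A at 0.234 M. The second wants the forms added up first. For each part of starting material at equilibrium, the solution holds 9.73 parts counted over starting material, target, both isomers and dormant form. Multiplying by the solubility gives 0.720 M: this is the capacity of the solution, the total it holds in dissolved forms at equilibrium when starting material stands at its solubility. The charge of 0.40 M is smaller, so the first chemist's saturated flask would need 1.80 times what was charged.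

My own reckoning goes round once more. If the charge has dissolved, starting material comes to 0.0411 M, which is below its solubility, so the assumption holds. The dormant form's way back has a smaller rate constant than the way back of any other step, and its half-life of 2.96 h is short against 6.0 d, so I expect thermodynamic control, with the shares given by the equilibrium ratios. That gives me a conversion of 89.7%, target at 12.3% and isomer of the product A at 32.6%.

The forecast takes the second side: forward and back rates have come level, conversion 89.5%, target 12.6%, isomer of the product A 33.2%, reasoning “so all 0.40 M of solid dissolves and the system reaches full equilibrium”. Its total of the ratios is 9.53 against my 9.73, and its isomer of the product A stands above mine.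

The flask gives forward and back rates have come level, with conversion 89.7%, target 12.3% and isomer of the product A 32.6%, so the second chemist's view stands. In this flask the charge fills 55.6% of the capacity, and half of the dissolving was done by 0.0989 d, short against 6.0 d, with solid substrate at 0% at 6.00 d. The first chemist's region is the neighbour flask with 1.6 M of solid substrate, above the capacity. Reckoned from the capacity, 55.0% of that charge should stay undissolved, and at 6.00 d that flask holds, of its charge, 55.0% as solid and 14.7% as isomer of the product A, with starting material at 0.0740 M.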